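**Plan**
1. Retrosynthesis: the lower pyran ring (O1, C2, C3, C4, C4a, C8a of the terminal unit) is cut at O1–C2 and C3–C4 (retro oxa-[4+2]) into an ortho-quinone methide on the lower phloroglucinol ring and a Z enol ester carrying ring B. Then the bond from C4 of the middle unit to the lower ring is cut to 3,5-bis(benzyloxy)phenol, and the upper C4–C8 bond to two epiafzelechin units.
2. Forward: (−)-epiafzelechin supplies the upper and middle pyran rings. The sequence is O-benzyl/3-O-acetyl monomer → C4 activation → 4β→8 dimer → C4 activation → C-flavanylation of the phenol ortho to its OH → boron-bridged ortho-CH2O (temporary dioxaborin ring) → thermal o-quinone methide/[4+2] closing the last pyran ring → deacylation → hydrogenolysis.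
3. Enabling feature: in the lower unit O1–C8a–C4a–C4H2 is an ortho-hydroxybenzyl array with an unsubstituted C4 on an electron-rich ring (an o-quinone methide retron). C2 carries the para-oxygenated ring B, which polarises a C2=C3 partner so that the aryl ends at C2 next to O1 and the oxygen at C3.
4. Stereochemistry: C2/C3 of the upper and middle units come from (−)-epiafzelechin. Both C4 centres (4β) arise by attack on the C4 cation anti to the 3-acetoxy group. Lower C2/C3 are cis because the alkene is Z, and (2R,3R) is assigned to the (R)-O-methylmandelate auxiliary.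

Key step: step 9

Remark: (−)-epiafzelechin, 3,5-bis(benzyloxy)phenol, 1-(benzyloxy)-4-ethynylbenzene and (R)-2-methoxy-2-phenylacetic acid are taken as purchasable. The flavan units are called U (upper), M (middle) and L (lower, terminal), and 4β means trans to the 3-oxygen of the same unit.

Step 1
Reactants: 1 (−)-epiafzelechin
Product: 2 5,7,4'-tri-O-benzyl-(−)-epiafzelechin
Conditions: BnBr (3.3 equiv), K2CO3, DMF, 0 °C → rt
Reagents that add atoms: benzyl bromide, BrCc1ccccc1
Why: Williamson O-benzylation of the three phenols under carbonate conditions leaves the less acidic secondary 3-OH free and creates no stereocentre, and early capping of the 4'-OH removes the para-quinone-methide pathway that could epimerise C2 in base.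

Step 2
Reactants: 2 5,7,4'-tri-O-benzyl-(−)-epiafzelechin
Product: 3 3-O-acetyl-5,7,4'-tri-O-benzyl-(−)-epiafzelechin
Conditions: Ac2O, pyridine, DMAP (cat.), CH2Cl2, rt
Reagents that add atoms: acetic anhydride, CC(=O)OC(C)=O
Why: DMAP-catalysed acylation of the single free secondary alcohol gives the 3-acetate, which later serves as a participating group at C4 and leaves the stereocentres untouched.

Step 3
Reactants: 3 3-O-acetyl-5,7,4'-tri-O-benzyl-(−)-epiafzelechin
Product: 4 3-O-acetyl-5,7,4'-tri-O-benzyl-4β-(2-ethoxyethoxy)epiafzelechin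
Conditions: DDQ (2 equiv), HOCH2CH2OEt, CH2Cl2, rt
Reagents that add atoms: 2-ethoxyethanol, CCOCCO
Why: DDQ benzylic oxidation (hydride abstraction at C4, stabilised by the 5,7-dialkoxy A ring) gives the C4 cation that the alcohol traps trans to the 3-acetoxy group (4β), the known oxidative C4 alkoxylation of O-benzylated flavan-3-ols.

Step 4
Reactants: 4 3-O-acetyl-5,7,4'-tri-O-benzyl-4β-(2-ethoxyethoxy)epiafzelechin; 3 3-O-acetyl-5,7,4'-tri-O-benzyl-(−)-epiafzelechin (4 equiv)
Product: 5 hexa-O-benzyl-epiafzelechin-(4β→8)-epiafzelechin 3(U),3(M)-di-O-acetate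
Conditions: TMSOTf (cat.), CH2Cl2, −78 °C
Reagents that add atoms: none
Why: Lewis-acid ionisation of the C4 ether regenerates the benzylic cation, bridged on the α face by the 3-acetate, and Friedel–Crafts attack by C8 of 3 (less hindered than C6, which lies between two benzyloxy groups) from the β face gives the 4β→8 bond as in established procyanidin couplings, with excess 3 suppressing chain growth.

Step 5
Reactants: 5 hexa-O-benzyl-epiafzelechin-(4β→8)-epiafzelechin 3(U),3(M)-di-O-acetate
Product: 6 dimer 5 carrying a 4β-(2-ethoxyethoxy) group on C4 of unit M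
Conditions: DDQ (2 equiv), HOCH2CH2OEt, CH2Cl2, rt
Reagents that add atoms: 2-ethoxyethanol, CCOCCO
Why: The same DDQ oxidative alkoxylation acts on the only remaining C4 methylene (unit M), and the alcohol again adds trans to the neighbouring 3-acetate.

Step 6
Reactants: 6 dimer carrying a 4β-(2-ethoxyethoxy) group on C4 of unit M; 7 3,5-bis(benzyloxy)phenol (8 equiv)
Product: 8 dimer bearing a 2-hydroxy-4,6-bis(benzyloxy)phenyl group at C4β of unit M
Conditions: BF3·OEt2 (cat.), CH2Cl2, −78 → −30 °C
Reagents that add atoms: none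
Why: Friedel–Crafts C-flavanylation in which the C4 cation of unit M is attacked from the β face (anti to the participating 3-acetate) by the phenol carbon ortho to its free OH, the site favoured over the carbon flanked by two benzyloxy groups by hindrance and by O-to-C migration of any aryl ether formed first, as 3,5-bis(benzyloxy)phenol shows with other stabilised benzylic cations.

Step 7
Reactants: 8 dimer bearing a 2-hydroxy-4,6-bis(benzyloxy)phenyl group at C4β of unit M
Product: 9 dimer bearing a 5,7-bis(benzyloxy)-2-phenyl-4H-1,3,2-benzodioxaborin-8-yl group at C4β of unit M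
Conditions: PhB(OH)2, (CH2O)n, EtCO2H (cat.), benzene, 80 °C, Dean–Stark
Reagents that add atoms: phenylboronic acid, OB(O)c1ccccc1; formaldehyde (as paraformaldehyde), C=O
Why: Boronic-acid-templated ortho-hydroxymethylation in which the aryl boronate formed at the lone phenol OH delivers formaldehyde to the only free ortho carbon and the benzylic alcohol closes the six-membered boronate, a temporary ring that stores the ortho-quinone methide without forming a stereocentre.

Step 8
Reactants: 10 1-(benzyloxy)-4-ethynylbenzene; 11 (R)-2-methoxy-2-phenylacetic acid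
Product: 12 (Z)-2-[4-(benzyloxy)phenyl]ethenyl (R)-2-methoxy-2-phenylacetate
Conditions: [RuCl2(p-cymene)]2 (cat.), P(4-ClC6H4)3, DMAP (cat.), PhMe, 60 °C
Reagents that add atoms: none
Why: Ruthenium-vinylidene-mediated anti-Markovnikov addition of the carboxylic acid to the terminal alkyne (hydro-oxycarbonylation) gives the Z enol ester, the geometry that later becomes the 2,3-cis relationship.

Step 9
Reactants: 9 dimer bearing the benzodioxaborin-8-yl group at C4β of unit M; 12 (Z)-2-[4-(benzyloxy)phenyl]ethenyl (R)-2-methoxy-2-phenylacetate (6 equiv)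
Product: 14 nona-O-benzyl-epiafzelechin-(4β→8)-epiafzelechin-(4β→8)-epiafzelechin 3(U)-O-acetate 3(M)-O-acetate 3(L)-O-[(R)-2-methoxy-2-phenylacetate], via lower-ring ortho-quinone methide 13 (not isolated)
Conditions: PhMe, 110–120 °C, sealed tube
Reagents that add atoms: none
Why: Proposed new method: heating 9 should extrude PhB=O by retro-[4+2] and unveil ortho-quinone methide 13 (O1=C8a–C4a=C4H2 of the lower A ring), which is captured by Z enol ester 12 in an inverse-electron-demand oxa-Diels–Alder reaction; the closest known reactions are chroman syntheses from benzodioxaborin- or Mannich-base-derived o-quinone methides with styrenes and enol ethers, here extended to a β-acyloxystyrene. The pyran ring closes by intermolecular [4+2] annulation (4π: O1=C8a–C4a=C4; 2π: C2=C3), making C4–C3 and O1–C2 in one asynchronous but concerted event. Regiochemistry of the dienophile is set by the para-benzyloxyphenyl group, which stabilises positive charge at C2 far better than the acyl-attenuated oxygen does at C3, so the aryl carbon bonds to O1 and the acyloxy carbon to the methide C4. The 2,3-cis relationship follows from suprafacial addition to the Z alkene (C4 is an unsubstituted CH2, so endo/exo is irrelevant), and the absolute sense (2R,3R) is assigned to the (R)-O-methylmandelate, whose phenyl group is expected to screen one face of the s-trans enol ester as in Diels–Alder reactions of dienyl O-methylmandelates, with the stereogenic C4 of unit M beside O1 as a second, untested bias. The step needs 4→8 connectivity and ortho regiochemistry, and both are locked in the substrate: the only free phenol oxygen of 8 (ortho to the interflavan carbon) became the quinone methide oxygen and the boron ring placed the CH2 on the only free carbon ortho to it. Excess 12 under neutral, acid-free conditions should outrun self-condensation of 13 and leave the acid-labile interflavan bonds and all esters untouched.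

Step 10
Reactants: 14 nona-O-benzyl trimer 3(U),3(M)-di-O-acetate 3(L)-O-[(R)-2-methoxy-2-phenylacetate]
Product: 15 nona-O-benzyl-epiafzelechin-(4β→8)-epiafzelechin-(4β→8)-epiafzelechin (three free 3-OH groups)
Conditions: NaOMe (cat.), MeOH/THF, rt
Reagents that add atoms: none
Why: Zemplén transesterification cleaves the two acetates and the mandelate without touching benzyl ethers, and with every phenol still protected no base-induced C2 epimerisation is possible.

Step 11
Reactants: 15 nona-O-benzyl-epiafzelechin-(4β→8)-epiafzelechin-(4β→8)-epiafzelechin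
Product: 16 epiafzelechin-(4β→8)-epiafzelechin-(4β→8)-epiafzelechin (target)
Conditions: H2 (1 atm), Pd(OH)2/C, THF/MeOH/H2O, rt
Reagents that add atoms: none
Why: Hydrogenolysis of the nine benzyl ethers over palladium hydroxide on carbon under neutral conditions leaves the interflavan bonds and all eight stereocentres intact, the standard final step of oligomeric flavan-3-ol syntheses.

**Compound list**

1 | (−)-epiafzelechin, (2R,3R)-2-(4-hydroxyphenyl)chroman-3,5,7-triol | Oc1ccc([C@H]2Oc3cc(O)cc(O)c3C[C@H]2O)cc1 | starting material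

2 | 5,7,4'-tri-O-benzyl-(−)-epiafzelechin | O(Cc5ccccc5)c1ccc([C@H]2Oc3cc(OCc5ccccc5)cc(OCc5ccccc5)c3C[C@H]2O)cc1 | intermediate

3 | 3-O-acetyl-5,7,4'-tri-O-benzyl-(−)-epiafzelechin | O(Cc5ccccc5)c1ccc([C@H]2Oc3cc(OCc5ccccc5)cc(OCc5ccccc5)c3C[C@H]2OC(C)=O)cc1 | intermediate

4 | 3-O-acetyl-5,7,4'-tri-O-benzyl-4β-(2-ethoxyethoxy)epiafzelechin (4-OR trans to 3-OAc) | O(Cc5ccccc5)c1ccc([C@H]2Oc3cc(OCc5ccccc5)cc(OCc5ccccc5)c3[C@H](OCCOCC)[C@H]2OC(C)=O)cc1 | intermediate

5 | hexa-O-benzyl-epiafzelechin-(4β→8)-epiafzelechin 3(U),3(M)-di-O-acetate (each unit 5,7,4'-tri-O-benzyl) | O(Cc5ccccc5)c1ccc([C@H]2Oc3c(c(OCc5ccccc5)cc(OCc5ccccc5)c3[C@H]3c4c(OCc5ccccc5)cc(OCc5ccccc5)cc4O[C@H](c4ccc(OCc5ccccc5)cc4)[C@@H]3OC(C)=O)C[C@H]2OC(C)=O)cc1 | intermediate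

6 | dimer 5 with a 4β-(2-ethoxyethoxy) group on C4 of unit M (trans to its 3-OAc) | O(Cc5ccccc5)c1ccc([C@H]2Oc3c(c(OCc5ccccc5)cc(OCc5ccccc5)c3[C@H]3c4c(OCc5ccccc5)cc(OCc5ccccc5)cc4O[C@H](c4ccc(OCc5ccccc5)cc4)[C@@H]3OC(C)=O)[C@H](OCCOCC)[C@H]2OC(C)=O)cc1 | intermediate

7 | 3,5-bis(benzyloxy)phenol | Oc1cc(OCc2ccccc2)cc(OCc2ccccc2)c1 | starting material

8 | dimer with a 2-hydroxy-4,6-bis(benzyloxy)phenyl group at C4β of unit M (C–C bond ortho to the phenol OH) | O(Cc5ccccc5)c1ccc([C@H]2Oc3c(c(OCc5ccccc5)cc(OCc5ccccc5)c3[C@H]3c4c(OCc5ccccc5)cc(OCc5ccccc5)cc4O[C@H](c4ccc(OCc5ccccc5)cc4)[C@@H]3OC(C)=O)[C@H](c3c(OCc5ccccc5)cc(OCc5ccccc5)cc3O)[C@H]2OC(C)=O)cc1 | intermediate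

9 | dimer with a 5,7-bis(benzyloxy)-2-phenyl-4H-1,3,2-benzodioxaborin-8-yl group at C4β of unit M (phenol O and ortho CH2O bridged by B–Ph) | O(Cc5ccccc5)c1ccc([C@H]2Oc3c(c(OCc5ccccc5)cc(OCc5ccccc5)c3[C@H]3c4c(OCc5ccccc5)cc(OCc5ccccc5)cc4O[C@H](c4ccc(OCc5ccccc5)cc4)[C@@H]3OC(C)=O)[C@H](c3c(OCc5ccccc5)cc(OCc5ccccc5)c4c3OB(c5ccccc5)OC4)[C@H]2OC(C)=O)cc1 | intermediate

10 | 1-(benzyloxy)-4-ethynylbenzene | C#Cc1ccc(OCc2ccccc2)cc1 | starting material

11 | (R)-2-methoxy-2-phenylacetic acid | CO[C@@H](C(=O)O)c1ccccc1 | starting material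

12 | (Z)-2-[4-(benzyloxy)phenyl]ethenyl (R)-2-methoxy-2-phenylacetate | CO[C@@H](C(=O)O/C=C\c1ccc(OCc2ccccc2)cc1)c1ccccc1 | intermediate

13 | lower-ring ortho-quinone methide: 3,5-bis(benzyloxy)-6-methylidenecyclohexa-2,4-dien-1-one bonded through its C2 to C4β of unit M of the dimer | O(Cc5ccccc5)c1ccc([C@H]2Oc3c(c(OCc5ccccc5)cc(OCc5ccccc5)c3[C@H]3c4c(OCc5ccccc5)cc(OCc5ccccc5)cc4O[C@H](c4ccc(OCc5ccccc5)cc4)[C@@H]3OC(C)=O)[C@H](C3=C(OCc5ccccc5)C=C(OCc5ccccc5)C(=C)C3=O)[C@H]2OC(C)=O)cc1 | intermediate (not isolated)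

14 | nona-O-benzyl-epiafzelechin-(4β→8)-epiafzelechin-(4β→8)-epiafzelechin, 3(U)-OAc, 3(M)-OAc, 3(L)-O-[(R)-2-methoxy-2-phenylacetyl] | O(Cc5ccccc5)c1ccc([C@H]2Oc3c(c(OCc5ccccc5)cc(OCc5ccccc5)c3[C@H]3c4c(OCc5ccccc5)cc(OCc5ccccc5)cc4O[C@H](c4ccc(OCc5ccccc5)cc4)[C@@H]3OC(C)=O)[C@H](c3c(OCc5ccccc5)cc(OCc5ccccc5)c4c3O[C@H](c3ccc(OCc5ccccc5)cc3)[C@H](OC(=O)[C@H](OC)c5ccccc5)C4)[C@H]2OC(C)=O)cc1 | intermediate

15 | nona-O-benzyl-epiafzelechin-(4β→8)-epiafzelechin-(4β→8)-epiafzelechin (free 3-OH on U, M and L) | O(Cc5ccccc5)c1ccc([C@H]2Oc3c(c(OCc5ccccc5)cc(OCc5ccccc5)c3[C@H]3c4c(OCc5ccccc5)cc(OCc5ccccc5)cc4O[C@H](c4ccc(OCc5ccccc5)cc4)[C@@H]3O)[C@H](c3c(OCc5ccccc5)cc(OCc5ccccc5)c4c3O[C@H](c3ccc(OCc5ccccc5)cc3)[C@H](O)C4)[C@H]2O)cc1 | intermediate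

16 | epiafzelechin-(4β→8)-epiafzelechin-(4β→8)-epiafzelechin (all units 2R,3R; both interflavan bonds trans to the adjacent 3-OH) | Oc1ccc([C@H]2Oc3c(c(O)cc(O)c3[C@H]3c4c(O)cc(O)cc4O[C@H](c4ccc(O)cc4)[C@@H]3O)[C@H](c3c(O)cc(O)c4c3O[C@H](c3ccc(O)cc3)[C@H](O)C4)[C@H]2O)cc1 | target

**Step count and risks**

Total step count: 11. Longest linear sequence: 10 steps (steps 1–7 and 9–11, from 1). Step 8 is a one-step branch.

Steps most likely to fail:

1. Step 9 (the step carrying the new-method label). The twisted, acyl-deactivated Z alkene may add too slowly, so that self-condensation of the quinone methide or its capture by electron-rich arene carbons takes over. A stepwise, zwitterionic addition with bond rotation could erode the cis relationship. Facial selectivity may be poor or reversed if the auxiliary and the resident chirality are mismatched. The fallback uses known chemistry and gives up the late annulation, bringing in the third pyran ring ready-made. It sets out from 6, which is condensed with an excess of monomer 3 (TMSOTf, CH2Cl2, −78 °C), the established Lewis-acid union of a C4-activated dimer with a flavan-3-ol nucleophile at C8. This gives nona-O-benzyl-epiafzelechin-(4β→8)-epiafzelechin-(4β→8)-epiafzelechin 3(U),3(M),3(L)-tri-O-acetate F1, and methanolysis under the conditions of step 10 comes back to the route at 15.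

2. Step 5. Over-oxidation at C4 (ketone or flavene formation), competing hydride abstraction at the doubly benzylic C4–H of unit U, and sluggish reaction of the hindered dimer may all lower the outcome. The fallback replaces oxidation of the dimer by orthogonal activation and sets out from 4. Treatment of 4 with 2,6-dimethylbenzenethiol and BF3·OEt2 (CH2Cl2, −78 °C) should give 3-O-acetyl-5,7,4'-tri-O-benzyl-4β-(2,6-dimethylphenylthio)epiafzelechin F2. An excess of this thioether, inert to the hard Lewis acid, then serves as the C8 nucleophile toward a second portion of 4 under BF3·OEt2 and gives the hexa-O-benzyl di-O-acetyl dimer carrying a 4β-(2,6-dimethylphenylthio) group on unit M F3. Thiophilic activation of the C–S bond with AgOTf in the presence of excess 7 comes back to the route at 8.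

3. Step 7. Acid and heat may cleave the interflavan bonds, PhB=O may be lost prematurely with oligomerisation of the quinone methide, and templating at the hindered phenol may stay incomplete. The fallback separates the carbon–carbon bond formation from the boron ring and sets out from 8. Magnesium-phenoxide-directed ortho-formylation (MgCl2, Et3N, (CH2O)n, THF, reflux) should give the dimer bearing a 3-formyl-2-hydroxy-4,6-bis(benzyloxy)phenyl group at C4β of unit M F4. Reduction with NaBH4 (THF/MeOH, 0 °C) gives the dimer bearing a 2-hydroxy-3-(hydroxymethyl)-4,6-bis(benzyloxy)phenyl group at C4β of unit M F5. Condensation of this diol with PhB(OH)2 (MgSO4, CH2Cl2, rt) comes back to the route at 9.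

**Further compounds**

F1 | step 9 | nona-O-benzyl-epiafzelechin-(4β→8)-epiafzelechin-(4β→8)-epiafzelechin 3(U),3(M),3(L)-tri-O-acetate | O(Cc5ccccc5)c1ccc([C@H]2Oc3c(c(OCc5ccccc5)cc(OCc5ccccc5)c3[C@H]3c4c(OCc5ccccc5)cc(OCc5ccccc5)cc4O[C@H](c4ccc(OCc5ccccc5)cc4)[C@@H]3OC(C)=O)[C@H](c3c(OCc5ccccc5)cc(OCc5ccccc5)c4c3O[C@H](c3ccc(OCc5ccccc5)cc3)[C@H](OC(C)=O)C4)[C@H]2OC(C)=O)cc1

F2 | step 5 | 3-O-acetyl-5,7,4'-tri-O-benzyl-4β-(2,6-dimethylphenylthio)epiafzelechin | O(Cc5ccccc5)c1ccc([C@H]2Oc3cc(OCc5ccccc5)cc(OCc5ccccc5)c3[C@H](Sc5c(C)cccc5C)[C@H]2OC(C)=O)cc1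

F3 | step 5 | hexa-O-benzyl-epiafzelechin-(4β→8)-epiafzelechin 3(U),3(M)-di-O-acetate with a 4β-(2,6-dimethylphenylthio) group on C4 of unit M | O(Cc5ccccc5)c1ccc([C@H]2Oc3c(c(OCc5ccccc5)cc(OCc5ccccc5)c3[C@H]3c4c(OCc5ccccc5)cc(OCc5ccccc5)cc4O[C@H](c4ccc(OCc5ccccc5)cc4)[C@@H]3OC(C)=O)[C@H](Sc5c(C)cccc5C)[C@H]2OC(C)=O)cc1

F4 | step 7 | dimer bearing a 3-formyl-2-hydroxy-4,6-bis(benzyloxy)phenyl group at C4β of unit M | O(Cc5ccccc5)c1ccc([C@H]2Oc3c(c(OCc5ccccc5)cc(OCc5ccccc5)c3[C@H]3c4c(OCc5ccccc5)cc(OCc5ccccc5)cc4O[C@H](c4ccc(OCc5ccccc5)cc4)[C@@H]3OC(C)=O)[C@H](c3c(OCc5ccccc5)cc(OCc5ccccc5)c(C=O)c3O)[C@H]2OC(C)=O)cc1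

F5 | step 7 | dimer bearing a 2-hydroxy-3-(hydroxymethyl)-4,6-bis(benzyloxy)phenyl group at C4β of unit M | O(Cc5ccccc5)c1ccc([C@H]2Oc3c(c(OCc5ccccc5)cc(OCc5ccccc5)c3[C@H]3c4c(OCc5ccccc5)cc(OCc5ccccc5)cc4O[C@H](c4ccc(OCc5ccccc5)cc4)[C@@H]3OC(C)=O)[C@H](c3c(OCc5ccccc5)cc(OCc5ccccc5)c(CO)c3O)[C@H]2OC(C)=O)cc1
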